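**Plan**

1. Retrosynthetic cuts: the MOM ether on O4′; O1–C2 of ring C (Mitsunobu); C3–C4 (auxiliary-controlled benzylation joining ring A to a ring-B acetic acid); then, in one operation, both aryl bonds of pyran ring D (C2′–O and C3′–CH) together with O–CMe2, back to an aryne and 3-methylbut-2-enal.
2. Enabling feature: C3′ of ring B lies between C2′ and the oxygen-bearing C4′. In a C2′≡C3′ aryne the σ-withdrawing C4′–O bond makes C2′ the electrophilic end, so the enal oxygen adds at C2′ and its carbonyl carbon at C3′. The resulting ortho-quinone methide closes ring D by oxa-6π electrocyclisation, with the ring oxygen remote from the future free OH.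
3. Forward, rings B and D: 2-bromoresorcinol → allyl and MOM ethers → Claisen rearrangement (side chain at C1′) → retro-Brook/triflation → ozonolysis to the arylacetate → aryne annulation (ring D) → acid → acyl oxazolidinone.
4. Forward, ring A: 3,5-dimethoxyphenol → silyl ether → lithiation between the two methoxy groups and prenylation → formylation → benzylic bromide.
5. Union: Evans alkylation (C3–C4), LiBH4, desilylation, Mitsunobu closure of ring C, MOM removal.
6. Stereochemistry: the single stereocentre C3 (R) is set in the Evans alkylation by (4R)-4-benzyl-1,3-oxazolidin-2-one and is no longer enolisable after the reduction.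

Key step: step 6

Remark: ring A is the dimethoxy-prenyl benzene ring, ring C its fused dihydropyran, ring B the 3-aryl ring (C1′ on C3, pyran oxygen on C2′, pyran CH on C3′, OH on C4′), ring D the dimethylpyran; compounds 1, 2, 12, 18, 21 and 23 are taken as purchasable.

**Route**

Step 1
Reactants: 1 2-bromobenzene-1,3-diol; 2 allyl bromide
Product: 3 2-bromo-3-(prop-2-en-1-yloxy)phenol
Conditions: 2 (1.0 equiv), K2CO3 (1.1 equiv), acetone, 56 °C; mono-ether separated from diol (recycled) and bis-ether
Reagents that add atoms: none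
Why: Williamson etherification of a symmetric diol, which should give a statistical mixture without any regiochemical issue because both hydroxyls are equivalent.

Step 2
Reactants: 3 2-bromo-3-(prop-2-en-1-yloxy)phenol
Product: 4 2-bromo-1-(methoxymethoxy)-3-(prop-2-en-1-yloxy)benzene
Conditions: NaH, DMF, 0 °C; then MOMCl, 0 to 25 °C
Reagents that add atoms: chloromethyl methyl ether, COCCl
Why: O-alkylation of the sodium phenoxide (Williamson-type acetal formation) installs the MOM group, which later polarises the aryne and protects O4′.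

Step 3
Reactants: 4 2-bromo-1-(methoxymethoxy)-3-(prop-2-en-1-yloxy)benzene
Product: 5 2-bromo-3-(methoxymethoxy)-6-(prop-2-en-1-yl)phenol
Conditions: N,N-diethylaniline, 190 °C, sealed tube, argon
Reagents that add atoms: none
Why: Aromatic Claisen rearrangement, in which the [3,3] shift should go to the only unsubstituted ortho carbon (the other carries Br) and tautomerisation restores the phenol.

Step 4
Reactants: 5 2-bromo-3-(methoxymethoxy)-6-(prop-2-en-1-yl)phenol
Product: 9 3-(methoxymethoxy)-6-(prop-2-en-1-yl)-2-(trimethylsilyl)phenyl trifluoromethanesulfonate, via silyl ether 6 (not isolated), via aryllithium 7 (not isolated), via lithium phenoxide 8 (not isolated)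
Conditions: (Me3Si)2NH, THF, 66 °C, then volatiles removed; n-BuLi (1.1 equiv), THF, −78 °C; Tf2O (1.2 equiv), −78 to 25 °C
Reagents that add atoms: hexamethyldisilazane, C[Si](C)(C)N[Si](C)(C)C; trifluoromethanesulfonic anhydride, O=S(=O)(OS(=O)(=O)C(F)(F)F)C(F)(F)F
Why: O-silylation, Br–Li exchange and anionic 1,3 O-to-C silyl shift (retro-Brook rearrangement) should place SiMe3 between the two oxygens, and the released phenoxide is trapped as the triflate, the standard construction of an ortho-silylaryl triflate.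

Step 5
Reactants: 9 3-(methoxymethoxy)-6-(prop-2-en-1-yl)-2-(trimethylsilyl)phenyl trifluoromethanesulfonate
Product: 11 methyl 2-[4-(methoxymethoxy)-2-(trifluoromethanesulfonyloxy)-3-(trimethylsilyl)phenyl]acetate, via arylacetaldehyde 10 (not isolated)
Conditions: O3/O2, CH2Cl2–2.5 M NaOH in MeOH (4:1), −78 °C; diluted with Et2O and water while cold
Reagents that add atoms: ozone, [O-][O+]=O; methanol, CO
Why: Ozonolysis in methanolic NaOH, in which the aldehyde from alkene cleavage is taken up as its hemiacetal and oxidised by ozone to the methyl ester in the same pot, while at −78 °C the aryl triflate and aryl silane should not be attacked by methoxide.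

Step 6
Reactants: 11 methyl 2-[4-(methoxymethoxy)-2-(trifluoromethanesulfonyloxy)-3-(trimethylsilyl)phenyl]acetate; 12 3-methylbut-2-enal
Product: 16 methyl 2-[5-(methoxymethoxy)-2,2-dimethyl-2H-chromen-8-yl]acetate, via aryne 13 (not isolated), via benzoxete 14 (not isolated), via ortho-quinone methide 15 (not isolated)
Conditions: CsF (3 equiv), 12 (5 equiv), MeCN, 25 °C, 11 added over 4 h
Reagents that add atoms: none
Why: Fluoride attacks silicon and the aryl anion expels the ortho triflate to give aryne 13; the electron-withdrawing C–O bond of the OMOM group next to one aryne carbon makes the remote aryne carbon (future C2′) the electrophilic end, so the enal oxygen adds there and the developing aryl anion next to OMOM (future C3′) closes on the carbonyl carbon, a stepwise polar [2+2] that forms the aryl–O and the aryl–C bond and gives benzoxete 14. Thermal 4π electrocyclic opening of the strained oxete gives ortho-quinone methide 15, whose 1-oxatriene unit closes by disrotatory oxa-6π electrocyclisation (O–CMe2 bond), which forms the 2,2-dimethyl-2H-pyran ring and restores aromaticity. The closest known reaction types are the annulation of arynes with α,β-unsaturated aldehydes to 2H-chromenes and the insertion of 3-alkoxyarynes into the C=O bond of formamides, which shows the same orientation. No stereocentre remains, because the oxete carbon becomes planar again on ring opening. The step needs regioselectivity across the two aryne carbons, which the inductive effect of the C4′ oxygen should secure and the CH2CO2Me group does not oppose, and chemoselectivity for carbonyl addition over other aryne pathways, which the excess of enal and the slow addition of 11 should favour.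

Step 7
Reactants: 16 methyl 2-[5-(methoxymethoxy)-2,2-dimethyl-2H-chromen-8-yl]acetate
Product: 17 2-[5-(methoxymethoxy)-2,2-dimethyl-2H-chromen-8-yl]acetic acid
Conditions: LiOH·H2O (3 equiv), THF–MeOH–H2O, 25 °C; then 1 M HCl to pH 4 at 0 °C
Reagents that add atoms: lithium hydroxide, [Li+].[OH-]
Why: Ester saponification by acyl–oxygen cleavage, under which the chromene and the MOM acetal are stable.

Step 8
Reactants: 17 2-[5-(methoxymethoxy)-2,2-dimethyl-2H-chromen-8-yl]acetic acid; 18 (4R)-4-benzyl-1,3-oxazolidin-2-one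
Product: 20 (4R)-4-benzyl-3-{2-[5-(methoxymethoxy)-2,2-dimethyl-2H-chromen-8-yl]acetyl}-1,3-oxazolidin-2-one, via mixed anhydride 19 (not isolated)
Conditions: t-BuCOCl (1.1 equiv), Et3N (2.5 equiv), THF, −20 °C; then LiCl (1.2 equiv), 18 (1.1 equiv), −20 to 25 °C
Reagents that add atoms: none
Why: N-acylation of the oxazolidinone through the mixed pivalic anhydride with LiCl/Et3N activation, in which the hindered pivaloyl carbonyl directs attack to the arylacetyl carbonyl.

Step 9
Reactants: 21 3,5-dimethoxyphenol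
Product: 22 (3,5-dimethoxyphenoxy)tri(propan-2-yl)silane
Conditions: i-Pr3SiCl, imidazole, DMF, 25 °C
Reagents that add atoms: chlorotri(propan-2-yl)silane, CC(C)[Si](Cl)(C(C)C)C(C)C
Why: Phenol silylation, giving a bulky, non-coordinating silyloxy group that shields its own ortho positions in the next step.

Step 10
Reactants: 22 (3,5-dimethoxyphenoxy)tri(propan-2-yl)silane; 23 1-bromo-3-methylbut-2-ene
Product: 25 [3,5-dimethoxy-4-(3-methylbut-2-en-1-yl)phenoxy]tri(propan-2-yl)silane, via aryllithium 24 (not isolated)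
Conditions: n-BuLi (1.2 equiv), THF, 0 to 25 °C; then 23, −78 to 25 °C
Reagents that add atoms: none
Why: Directed ortho-metalation at the carbon flanked by both methoxy groups, followed by SN2 alkylation with the allylic bromide, should place the prenyl group between the two OMe groups.

Step 11
Reactants: 25 [3,5-dimethoxy-4-(3-methylbut-2-en-1-yl)phenoxy]tri(propan-2-yl)silane
Product: 26 2,4-dimethoxy-3-(3-methylbut-2-en-1-yl)-6-[tri(propan-2-yl)silyloxy]benzaldehyde
Conditions: POCl3 (1.5 equiv), DMF, 0 to 25 °C; then aq NaOAc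
Reagents that add atoms: N,N-dimethylformamide, CN(C)C=O; water, O
Why: Vilsmeier–Haack formylation, for which the only free ring positions are two equivalent carbons activated by three oxygen substituents, so no regiochemical choice arises.

Step 12
Reactants: 26 2,4-dimethoxy-3-(3-methylbut-2-en-1-yl)-6-[tri(propan-2-yl)silyloxy]benzaldehyde
Product: 27 {2,4-dimethoxy-3-(3-methylbut-2-en-1-yl)-6-[tri(propan-2-yl)silyloxy]phenyl}methanol
Conditions: NaBH4, MeOH–THF, 0 °C
Reagents that add atoms: none
Why: Hydride reduction of the aldehyde, which leaves the alkene and the silyl ether untouched.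

Step 13
Reactants: 27 {2,4-dimethoxy-3-(3-methylbut-2-en-1-yl)-6-[tri(propan-2-yl)silyloxy]phenyl}methanol
Product: 28 [2-(bromomethyl)-3,5-dimethoxy-4-(3-methylbut-2-en-1-yl)phenoxy]tri(propan-2-yl)silane
Conditions: PBr3 (0.4 equiv), pyridine (0.1 equiv), Et2O, −20 °C; cold aq NaHCO3 wash, dried, used at once as a cold solution
Reagents that add atoms: phosphorus tribromide, BrP(Br)Br
Why: Bromide substitution of the benzylic alcohol through its phosphite ester, run cold and without purification because the electron-rich benzylic bromide ionises easily.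

Step 14
Reactants: 20 (4R)-4-benzyl-3-{2-[5-(methoxymethoxy)-2,2-dimethyl-2H-chromen-8-yl]acetyl}-1,3-oxazolidin-2-one; 28 [2-(bromomethyl)-3,5-dimethoxy-4-(3-methylbut-2-en-1-yl)phenoxy]tri(propan-2-yl)silane
Product: 30 (4R)-4-benzyl-3-[(2R)-3-{2,4-dimethoxy-3-(3-methylbut-2-en-1-yl)-6-[tri(propan-2-yl)silyloxy]phenyl}-2-[5-(methoxymethoxy)-2,2-dimethyl-2H-chromen-8-yl]propanoyl]-1,3-oxazolidin-2-one, via sodium enolate 29 (not isolated)
Conditions: NaN(SiMe3)2 (1.05 equiv), THF, −78 °C; then 28 (1.3 equiv), −78 to −45 °C; AcOH quench at −78 °C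
Reagents that add atoms: none
Why: Evans asymmetric alkylation, in which the chelated (Z)-sodium enolate is shielded on one face by the benzyl group of the (4R)-auxiliary, so the benzylic bromide should add to the opposite face and set the new centre as R (priorities C=O > aryl > CH2Ar).

Step 15
Reactants: 30 the alkylated imide
Product: 31 (2R)-3-{2,4-dimethoxy-3-(3-methylbut-2-en-1-yl)-6-[tri(propan-2-yl)silyloxy]phenyl}-2-[5-(methoxymethoxy)-2,2-dimethyl-2H-chromen-8-yl]propan-1-ol
Conditions: LiBH4 (2.5 equiv), MeOH (2.5 equiv), THF, 0 °C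
Reagents that add atoms: none
Why: Reductive cleavage of the N-acyl oxazolidinone by hydride attack at the exocyclic carbonyl, which releases the auxiliary and should not epimerise the α-aryl centre.

Step 16
Reactants: 31 the silyl-protected alcohol
Product: 32 2-{(2R)-3-hydroxy-2-[5-(methoxymethoxy)-2,2-dimethyl-2H-chromen-8-yl]propyl}-3,5-dimethoxy-4-(3-methylbut-2-en-1-yl)phenol
Conditions: Bu4NF (1.1 equiv), THF, 0 °C; then water
Reagents that add atoms: none
Why: Fluoride-induced cleavage of the aryl silyl ether, driven by the Si–F bond, to which the chromene, the prenyl group and the MOM acetal are inert.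

Step 17
Reactants: 32 the phenol alcohol
Product: 33 (3R)-5,7-dimethoxy-3-[5-(methoxymethoxy)-2,2-dimethyl-2H-chromen-8-yl]-6-(3-methylbut-2-en-1-yl)-3,4-dihydro-2H-chromene
Conditions: PPh3 (1.5 equiv), diisopropyl azodicarboxylate (1.5 equiv), THF (0.02 M), 0 to 25 °C
Reagents that add atoms: none
Why: Intramolecular Mitsunobu etherification, a 6-exo-tet displacement at the activated primary carbon by the only free phenol, should close ring C without touching the stereocentre.

Step 18
Reactants: 33 the MOM ether of the target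
Product: 34 Kanzonol I
Conditions: 3 M aq HCl–MeOH (1:9), 40 °C, stopped at full conversion
Reagents that add atoms: none
Why: Acid-catalysed cleavage of the MOM acetal through its oxocarbenium ion with transfer of the CH2 unit to methanol, a deprotection with close precedent on prenylated chromene phenols.

**Compound list**

1 | 2-bromobenzene-1,3-diol | Oc1cccc(O)c1Br | starting material
2 | allyl bromide | C=CCBr | starting material
3 | 2-bromo-3-(prop-2-en-1-yloxy)phenol | C=CCOc1cccc(O)c1Br | intermediate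
4 | 2-bromo-1-(methoxymethoxy)-3-(prop-2-en-1-yloxy)benzene | C=CCOc1cccc(OCOC)c1Br | intermediate
5 | 2-bromo-3-(methoxymethoxy)-6-(prop-2-en-1-yl)phenol | C=CCc1ccc(OCOC)c(Br)c1O | intermediate
6 | [2-bromo-3-(methoxymethoxy)-6-(prop-2-en-1-yl)phenoxy]trimethylsilane | C=CCc1ccc(OCOC)c(Br)c1O[Si](C)(C)C | intermediate
7 | [2-(methoxymethoxy)-5-(prop-2-en-1-yl)-6-(trimethylsilyloxy)phenyl]lithium | C=CCc1ccc(OCOC)c([Li])c1O[Si](C)(C)C | intermediate
8 | lithium 3-(methoxymethoxy)-6-(prop-2-en-1-yl)-2-(trimethylsilyl)phenoxide | C=CCc1ccc(OCOC)c([Si](C)(C)C)c1[O-].[Li+] | intermediate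
9 | 3-(methoxymethoxy)-6-(prop-2-en-1-yl)-2-(trimethylsilyl)phenyl trifluoromethanesulfonate | C=CCc1ccc(OCOC)c([Si](C)(C)C)c1OS(=O)(=O)C(F)(F)F | intermediate
10 | 2-[4-(methoxymethoxy)-2-(trifluoromethanesulfonyloxy)-3-(trimethylsilyl)phenyl]acetaldehyde | O=CCc1ccc(OCOC)c([Si](C)(C)C)c1OS(=O)(=O)C(F)(F)F | intermediate
11 | methyl 2-[4-(methoxymethoxy)-2-(trifluoromethanesulfonyloxy)-3-(trimethylsilyl)phenyl]acetate | COC(=O)Cc1ccc(OCOC)c([Si](C)(C)C)c1OS(=O)(=O)C(F)(F)F | intermediate
12 | 3-methylbut-2-enal | CC(C)=CC=O | starting material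
13 | methyl 2-[4-(methoxymethoxy)-2,3-didehydrophenyl]acetate (aryne) | COC(=O)CC1=CC=C(OCOC)C#C1 | intermediate
14 | methyl 2-[3-(methoxymethoxy)-2-(2-methylprop-1-en-1-yl)-2H-benzo[b]oxet-6-yl]acetate | COC(=O)Cc1ccc(OCOC)c2c1OC2C=C(C)C | intermediate
15 | methyl 2-[(5Z)-4-(methoxymethoxy)-5-(3-methylbut-2-en-1-ylidene)-6-oxocyclohexa-1,3-dien-1-yl]acetate | O=C1C(CC(=O)OC)=CC=C(OCOC)/C1=C/C=C(C)C | intermediate
16 | methyl 2-[5-(methoxymethoxy)-2,2-dimethyl-2H-chromen-8-yl]acetate | COC(=O)Cc1ccc(OCOC)c2c1OC(C)(C)C=C2 | intermediate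
17 | 2-[5-(methoxymethoxy)-2,2-dimethyl-2H-chromen-8-yl]acetic acid | OC(=O)Cc1ccc(OCOC)c2c1OC(C)(C)C=C2 | intermediate
18 | (4R)-4-benzyl-1,3-oxazolidin-2-one | O=C1N[C@H](Cc2ccccc2)CO1 | starting material
19 | 2-[5-(methoxymethoxy)-2,2-dimethyl-2H-chromen-8-yl]acetic 2,2-dimethylpropanoic anhydride | CC(C)(C)C(=O)OC(=O)Cc1ccc(OCOC)c2c1OC(C)(C)C=C2 | intermediate
20 | (4R)-4-benzyl-3-{2-[5-(methoxymethoxy)-2,2-dimethyl-2H-chromen-8-yl]acetyl}-1,3-oxazolidin-2-one | O=C(Cc1ccc(OCOC)c2c1OC(C)(C)C=C2)N1[C@H](Cc2ccccc2)COC1=O | intermediate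
21 | 3,5-dimethoxyphenol | COc1cc(O)cc(OC)c1 | starting material
22 | (3,5-dimethoxyphenoxy)tri(propan-2-yl)silane | COc1cc(OC)cc(O[Si](C(C)C)(C(C)C)C(C)C)c1 | intermediate
23 | 1-bromo-3-methylbut-2-ene | CC(C)=CCBr | starting material
24 | {2,6-dimethoxy-4-[tri(propan-2-yl)silyloxy]phenyl}lithium | COc1cc(O[Si](C(C)C)(C(C)C)C(C)C)cc(OC)c1[Li] | intermediate
25 | [3,5-dimethoxy-4-(3-methylbut-2-en-1-yl)phenoxy]tri(propan-2-yl)silane | COc1cc(O[Si](C(C)C)(C(C)C)C(C)C)cc(OC)c1CC=C(C)C | intermediate
26 | 2,4-dimethoxy-3-(3-methylbut-2-en-1-yl)-6-[tri(propan-2-yl)silyloxy]benzaldehyde | COc1cc(O[Si](C(C)C)(C(C)C)C(C)C)c(C=O)c(OC)c1CC=C(C)C | intermediate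
27 | {2,4-dimethoxy-3-(3-methylbut-2-en-1-yl)-6-[tri(propan-2-yl)silyloxy]phenyl}methanol | COc1cc(O[Si](C(C)C)(C(C)C)C(C)C)c(CO)c(OC)c1CC=C(C)C | intermediate
28 | [2-(bromomethyl)-3,5-dimethoxy-4-(3-methylbut-2-en-1-yl)phenoxy]tri(propan-2-yl)silane | COc1cc(O[Si](C(C)C)(C(C)C)C(C)C)c(CBr)c(OC)c1CC=C(C)C | intermediate
29 | sodium (Z)-enolate of imide 20 | [Na+].[O-]/C(=C\c1ccc(OCOC)c2c1OC(C)(C)C=C2)N1[C@H](Cc2ccccc2)COC1=O | intermediate
30 | (4R)-4-benzyl-3-[(2R)-3-{2,4-dimethoxy-3-(3-methylbut-2-en-1-yl)-6-[tri(propan-2-yl)silyloxy]phenyl}-2-[5-(methoxymethoxy)-2,2-dimethyl-2H-chromen-8-yl]propanoyl]-1,3-oxazolidin-2-one | COc1cc(O[Si](C(C)C)(C(C)C)C(C)C)c(C[C@H](c2ccc(OCOC)c3c2OC(C)(C)C=C3)C(=O)N2[C@H](Cc3ccccc3)COC2=O)c(OC)c1CC=C(C)C | intermediate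
31 | (2R)-3-{2,4-dimethoxy-3-(3-methylbut-2-en-1-yl)-6-[tri(propan-2-yl)silyloxy]phenyl}-2-[5-(methoxymethoxy)-2,2-dimethyl-2H-chromen-8-yl]propan-1-ol | COc1cc(O[Si](C(C)C)(C(C)C)C(C)C)c(C[C@H](c2ccc(OCOC)c3c2OC(C)(C)C=C3)CO)c(OC)c1CC=C(C)C | intermediate
32 | 2-{(2R)-3-hydroxy-2-[5-(methoxymethoxy)-2,2-dimethyl-2H-chromen-8-yl]propyl}-3,5-dimethoxy-4-(3-methylbut-2-en-1-yl)phenol | COc1cc(O)c(C[C@H](c2ccc(OCOC)c3c2OC(C)(C)C=C3)CO)c(OC)c1CC=C(C)C | intermediate
33 | (3R)-5,7-dimethoxy-3-[5-(methoxymethoxy)-2,2-dimethyl-2H-chromen-8-yl]-6-(3-methylbut-2-en-1-yl)-3,4-dihydro-2H-chromene | COc1cc2c(c(OC)c1CC=C(C)C)C[C@H](c1ccc(OCOC)c3c1OC(C)(C)C=C3)CO2 | intermediate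
34 | Kanzonol I, 8-[(3R)-5,7-dimethoxy-6-(3-methylbut-2-en-1-yl)-3,4-dihydro-2H-chromen-3-yl]-2,2-dimethyl-2H-chromen-5-ol | COc1cc2c(c(OC)c1CC=C(C)C)C[C@H](c1ccc(O)c3c1OC(C)(C)C=C3)CO2 | target

**Summary**

Total steps: 18. Longest linear sequence: 13 steps (steps 1 to 8, then 14 to 18); the ring-A branch (steps 9 to 13) joins at step 14.

Steps most likely to fail, with fallbacks:

Step 6 (key step). The aryne may be intercepted by the neighbouring ester carbonyl or by a second aryne, or the enal oxygen may add at the wrong aryne carbon, so that ring D forms poorly or with the wrong orientation. The fallback avoids the aryne and sets out from phenol 5, in which Br already marks C3′ and OH marks C2′. Cleavage of the allyl group and reduction (OsO4 cat., NaIO4, 2,6-lutidine, dioxane–water; then NaBH4) should give 2-[3-bromo-2-hydroxy-4-(methoxymethoxy)phenyl]ethan-1-ol F1. Deprotonation of both hydroxyls, Br–Li exchange (MeLi, then t-BuLi, THF, −78 °C) and addition to 3-methylbut-2-enal 12 should give 1-[2-hydroxy-3-(2-hydroxyethyl)-6-(methoxymethoxy)phenyl]-3-methylbut-2-en-1-ol F2. On heating in toluene F2 should lose water to the ortho-quinone methide and close by the same oxa-6π electrocyclisation to 2-[5-(methoxymethoxy)-2,2-dimethyl-2H-chromen-8-yl]ethan-1-ol F3. Oxidation (TEMPO cat., PhI(OAc)2, MeCN–water) comes back to the route at acid 17.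

Step 14. The electron-rich benzylic bromide 28 may ionise and self-condense before it alkylates the enolate, and any excess base may epimerise the α-aryl imide. The fallback forms the same C3–C4 bond from the stable aldehyde and sets out from acid 17 and aldehyde 26. Perkin condensation (Ac2O, Et3N, 100 °C) should give (2E)-3-{2,4-dimethoxy-3-(3-methylbut-2-en-1-yl)-6-[tri(propan-2-yl)silyloxy]phenyl}-2-[5-(methoxymethoxy)-2,2-dimethyl-2H-chromen-8-yl]prop-2-enoic acid F4. Carboxylate-directed asymmetric hydrogenation (H2, Ru(OAc)2(H8-BINAP), MeOH, ligand antipode chosen for the 2R acid) should leave the unconjugated prenyl and chromene double bonds alone and give (2R)-3-{2,4-dimethoxy-3-(3-methylbut-2-en-1-yl)-6-[tri(propan-2-yl)silyloxy]phenyl}-2-[5-(methoxymethoxy)-2,2-dimethyl-2H-chromen-8-yl]propanoic acid F5. Reduction with LiAlH4 (THF, 0 °C) comes back to the route at alcohol 31.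

Step 11. The chloroiminium and HCl medium may strip the silyl ether or add to the prenyl double bond, and substitution next to the bulky silyloxy group may be slow. The fallback sets out from 25. Bu4NF should give 3,5-dimethoxy-4-(3-methylbut-2-en-1-yl)phenol F6. Magnesium-mediated ortho-formylation (MgCl2, Et3N, paraformaldehyde, MeCN, reflux), which is specific for the carbon next to a free phenol and here meets two equivalent ortho carbons, should give 6-hydroxy-2,4-dimethoxy-3-(3-methylbut-2-en-1-yl)benzaldehyde F7. Silylation (i-Pr3SiOTf, 2,6-lutidine, CH2Cl2) comes back to the route at aldehyde 26.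

Further compounds
F1 | step 6 | 2-[3-bromo-2-hydroxy-4-(methoxymethoxy)phenyl]ethan-1-ol | OCCc1ccc(OCOC)c(Br)c1O
F2 | step 6 | 1-[2-hydroxy-3-(2-hydroxyethyl)-6-(methoxymethoxy)phenyl]-3-methylbut-2-en-1-ol | CC(C)=CC(O)c1c(OCOC)ccc(CCO)c1O
F3 | step 6 | 2-[5-(methoxymethoxy)-2,2-dimethyl-2H-chromen-8-yl]ethan-1-ol | OCCc1ccc(OCOC)c2c1OC(C)(C)C=C2
F4 | step 14 | (2E)-3-{2,4-dimethoxy-3-(3-methylbut-2-en-1-yl)-6-[tri(propan-2-yl)silyloxy]phenyl}-2-[5-(methoxymethoxy)-2,2-dimethyl-2H-chromen-8-yl]prop-2-enoic acid | OC(=O)/C(=C/c1c(OC)c(CC=C(C)C)c(OC)cc1O[Si](C(C)C)(C(C)C)C(C)C)c1ccc(OCOC)c2c1OC(C)(C)C=C2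
F5 | step 14 | (2R)-3-{2,4-dimethoxy-3-(3-methylbut-2-en-1-yl)-6-[tri(propan-2-yl)silyloxy]phenyl}-2-[5-(methoxymethoxy)-2,2-dimethyl-2H-chromen-8-yl]propanoic acid | COc1cc(O[Si](C(C)C)(C(C)C)C(C)C)c(C[C@H](c2ccc(OCOC)c3c2OC(C)(C)C=C3)C(=O)O)c(OC)c1CC=C(C)C
F6 | step 11 | 3,5-dimethoxy-4-(3-methylbut-2-en-1-yl)phenol | COc1cc(O)cc(OC)c1CC=C(C)C
F7 | step 11 | 6-hydroxy-2,4-dimethoxy-3-(3-methylbut-2-en-1-yl)benzaldehyde | COc1cc(O)c(C=O)c(OC)c1CC=C(C)C
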